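The route disconnects the C12–C13 bond, so that ring A, the cyclohexane C7–C8–C15–C14–C13–C12, is closed onto a preformed cyclopentenone-fused azacyclononadiene (rings B and C). In one SmI2 operation a Sharpless-derived α,β-epoxy aldehyde is opened to the C15 carbinol and its chelated C13 ketyl adds 6-exo to C12, the β-carbon of the C5 enone. This creates the quaternary spiro centre C12, the cis A/B fusion and the C13 carbinol, and turns the cross-conjugated C2=C3 vinyl unit into the C3=C4 enone. The precursor is a 5/9-bicyclic dienone, made by Stork–Danheiser transposition and ring-closing metathesis, with the epoxy aldehyde chain on C7.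

Key step: step 15

Remark on labels: ring C (azonine) is N–C1–C2–C3–C4–C12–C11–C10–C9, ring B is C4–C5(=O)–C6–C7–C12, ring A is C7–C8–C15(C16H3)–C14–C13–C12. Assumption: 1,4-dioxaspiro[4.4]nonan-7-one and RAMP are bought.

Step 1
Reactants: 1 3-methylbut-2-en-1-ol
Product: 2 tert-butyl(dimethyl)[(3-methylbut-2-en-1-yl)oxy]silane
Conditions: TBSCl, imidazole, CH2Cl2, 0 °C to rt
Reagents that add atoms: tert-butyl(chloro)dimethylsilane, CC(C)(C)[Si](C)(C)Cl
Why: Standard silyl ether formation masks the hydroxyl for the oxidation, bromination and azaenolate alkylation that follow.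

Step 2
Reactants: 2 tert-butyl(dimethyl)[(3-methylbut-2-en-1-yl)oxy]silane
Product: 3 (2E)-4-{[tert-butyl(dimethyl)silyl]oxy}-2-methylbut-2-en-1-ol
Conditions: SeO2 (cat.), t-BuOOH, salicylic acid (cat.), CH2Cl2, rt
Reagents that add atoms: tert-butyl hydroperoxide, CC(C)(C)OO
Why: Riley allylic oxidation hydroxylates the methyl group trans to the CH2O chain of the trisubstituted alkene, so the alcohol should form with E geometry.

Step 3
Reactants: 3 (2E)-4-{[tert-butyl(dimethyl)silyl]oxy}-2-methylbut-2-en-1-ol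
Product: 4 {[(2E)-4-bromo-3-methylbut-2-en-1-yl]oxy}(tert-butyl)dimethylsilane
Conditions: CBr4, PPh3, CH2Cl2, 0 °C
Reagents that add atoms: carbon tetrabromide, BrC(Br)(Br)Br
Why: Appel bromination converts the primary allylic alcohol into the SN2-reactive allylic bromide without allylic transposition.

Step 4
Reactants: 5 N-methylprop-2-en-1-amine; 6 1-bromo-3-chloropropane
Product: 7 3-chloro-N-methyl-N-(prop-2-en-1-yl)propan-1-amine
Conditions: K2CO3, MeCN, rt (6 in excess)
Reagents that add atoms: none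
Why: Chemoselective N-alkylation, since the secondary amine displaces bromide much faster than chloride and the chloride is kept for Grignard formation.

Step 5
Reactants: 8 1,4-dioxaspiro[4.4]nonan-7-one; 9 (2R)-2-(methoxymethyl)pyrrolidin-1-amine (RAMP)
Product: 10 (2R)-N-(1,4-dioxaspiro[4.4]nonan-7-ylidene)-2-(methoxymethyl)pyrrolidin-1-amine
Conditions: cyclohexane, reflux, water separator
Reagents that add atoms: none
Why: Hydrazone condensation attaches the chiral auxiliary needed for the Enders RAMP-hydrazone alkylation.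

Step 6
Reactants: 10 (2R)-N-(1,4-dioxaspiro[4.4]nonan-7-ylidene)-2-(methoxymethyl)pyrrolidin-1-amine; 4 {[(2E)-4-bromo-3-methylbut-2-en-1-yl]oxy}(tert-butyl)dimethylsilane
Product: 11 (2R)-N-[(8S)-8-[(2E)-4-{[tert-butyl(dimethyl)silyl]oxy}-2-methylbut-2-en-1-yl]-1,4-dioxaspiro[4.4]nonan-7-ylidene]-2-(methoxymethyl)pyrrolidin-1-amine
Conditions: LiN(iPr)2, THF, 0 °C; then 4, −100 to −78 °C
Reagents that add atoms: none
Why: Enders RAMP-hydrazone alkylation, in which the base removes a proton from the less hindered α-CH2 remote from the ketal and the chelated azaenolate is alkylated on the face away from the methoxymethyl arm, which should set the future C7 centre as 8S.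

Step 7
Reactants: 11 alkylated RAMP hydrazone
Product: 12 (8S)-8-[(2E)-4-{[tert-butyl(dimethyl)silyl]oxy}-2-methylbut-2-en-1-yl]-1,4-dioxaspiro[4.4]nonan-7-one
Conditions: sat. aq. oxalic acid, Et2O, rt
Reagents that add atoms: water, O
Why: Mild two-phase hydrazone hydrolysis should regenerate the ketone without epimerising the α-stereocentre and return the auxiliary.

Step 8
Reactants: 12 (8S)-8-[(2E)-4-{[tert-butyl(dimethyl)silyl]oxy}-2-methylbut-2-en-1-yl]-1,4-dioxaspiro[4.4]nonan-7-one
Product: 13 (5S)-3-ethoxy-5-[(2E)-4-hydroxy-2-methylbut-2-en-1-yl]cyclopent-2-en-1-one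
Conditions: PPTS (cat.), abs. EtOH, 50 °C
Reagents that add atoms: ethanol, CCO
Why: Acid-catalysed alcoholysis, in which the β-keto ketal ionises and loses the C4 proton to give the vinylogous ester with the carbonyl kept next to C7, while the primary silyl ether is cleaved under the same conditions.

Step 9
Reactants: 13 (5S)-3-ethoxy-5-[(2E)-4-hydroxy-2-methylbut-2-en-1-yl]cyclopent-2-en-1-one
Product: 14 (5S)-2-bromo-3-ethoxy-5-[(2E)-4-hydroxy-2-methylbut-2-en-1-yl]cyclopent-2-en-1-one
Conditions: NBS, CH2Cl2, 0 °C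
Reagents that add atoms: N-bromosuccinimide, O=C1CCC(=O)N1Br
Why: Electrophilic α-bromination of the electron-rich C2 position of a vinylogous ester, which should be faster than any reaction at the isolated alkene.

Step 10
Reactants: 14 (5S)-2-bromo-3-ethoxy-5-[(2E)-4-hydroxy-2-methylbut-2-en-1-yl]cyclopent-2-en-1-one
Product: 15 (5S)-2-ethenyl-3-ethoxy-5-[(2E)-4-hydroxy-2-methylbut-2-en-1-yl]cyclopent-2-en-1-one
Conditions: Bu3Sn(CH=CH2), Pd(PPh3)4 (cat.), toluene, 90 °C
Reagents that add atoms: tributyl(ethenyl)stannane, C=C[Sn](CCCC)(CCCC)CCCC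
Why: Stille coupling under zerovalent palladium catalysis installs the vinyl group (future C3) needed for metathesis and for the later enone relocation.

Step 11
Reactants: 15 (5S)-2-ethenyl-3-ethoxy-5-[(2E)-4-hydroxy-2-methylbut-2-en-1-yl]cyclopent-2-en-1-one
Product: 16 (5R)-2-ethenyl-3-ethoxy-5-{[(2S,3S)-3-(hydroxymethyl)-2-methyloxiran-2-yl]methyl}cyclopent-2-en-1-one (ring centre spatially unchanged; the descriptor changes by priority only)
Conditions: Ti(OiPr)4 (cat.), L-(+)-diethyl tartrate (cat.), t-BuOOH, 4 Å MS, CH2Cl2, −20 °C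
Reagents that add atoms: tert-butyl hydroperoxide, CC(C)(C)OO
Why: Sharpless asymmetric epoxidation of the E-trisubstituted primary allylic alcohol, where the L-(+)-tartrate catalyst should give the (2S,3S)-epoxy alcohol and so fix C15 (and the sacrificial C14 centre) under reagent control.

Step 12
Reactants: 16 epoxy alcohol vinylogous ester; 7 3-chloro-N-methyl-N-(prop-2-en-1-yl)propan-1-amine
Product: 19 (4S)-2-ethenyl-4-{[(2S,3S)-3-(hydroxymethyl)-2-methyloxiran-2-yl]methyl}-3-{3-[methyl(prop-2-en-1-yl)amino]propyl}cyclopent-2-en-1-one, via Grignard reagent 17 (not isolated), via tertiary carbinol 18 (not isolated)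
Conditions: 7, Mg, THF, 50 °C; then 16, THF, −78 to −20 °C; aq. citrate buffer (pH 4.5), 0 °C; NaHCO3
Reagents that add atoms: water, O
Why: Stork–Danheiser transposition, in which 1,2-addition of the aminopropyl Grignard reagent to the C12 carbonyl and mild acidic hydrolysis move the carbonyl to C5, the pH being kept at 4–5 so that the epoxy alcohol should survive and C7 stay untouched.

Step 13
Reactants: 19 (4S)-2-ethenyl-4-{[(2S,3S)-3-(hydroxymethyl)-2-methyloxiran-2-yl]methyl}-3-{3-[methyl(prop-2-en-1-yl)amino]propyl}cyclopent-2-en-1-one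
Product: 20 (3S,9Z)-3-{[(2S,3S)-3-(hydroxymethyl)-2-methyloxiran-2-yl]methyl}-7-methyl-3,4,5,6,7,8-hexahydrocyclopenta[e]azonin-1(2H)-one (ring B/C dienone: C5=O, C4=C12, Z-C2=C3, chain on C7)
Conditions: TsOH·H2O (1.0 equiv), second-generation Grubbs catalyst (10 mol%), ClCH2CH2Cl (1 mM), 70 °C; aq. NaHCO3
Reagents that add atoms: none
Why: Ring-closing metathesis between the N-allyl and C4-vinyl groups, which the cyclopentenone double bond holds cis, should close the nine-membered ring as the Z-diene, with the amine protonated to spare the ruthenium carbene.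

Step 14
Reactants: 20 bicyclic dienone epoxy alcohol
Product: 21 (2R,3S)-3-methyl-3-{[(3S,9Z)-7-methyl-1-oxo-1,2,3,4,5,6,7,8-octahydrocyclopenta[e]azonin-3-yl]methyl}oxirane-2-carbaldehyde
Conditions: Dess–Martin periodinane, NaHCO3, CH2Cl2, 0 °C
Reagents that add atoms: none
Why: Dess–Martin oxidation of the primary epoxy alcohol gives the α,β-epoxy aldehyde under buffered conditions that should not epimerise C14.

Step 15
Reactants: 21 epoxy aldehyde dienone
Product: 24 (3E,7S,12S,13S,15S)-13,15-dihydroxy enone (de-O-acetyl target), via hydroxy aldehyde 22 (not isolated), via deconjugated enone diol 23 (not isolated)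
Conditions: SmI2 (5 equiv), MeOH, THF, −78 to −40 °C; aq. NaHCO3; then DBU (cat.), CH2Cl2, 0 °C
Reagents that add atoms: none
Why: Divalent samarium reduces the α,β-epoxy aldehyde to a ketyl that cleaves the adjacent C14–O bond and, after a second electron and protonation, gives the β-alkoxide aldehyde 22; renewed electron transfer forms the C13 ketyl, which adds to C12 of the dienone, and the dienyl radical is reduced to a samarium dienolate that is protonated and then equilibrated by DBU to the conjugated C3=C4 enone. The closest known reaction types are the SmI2 reduction of α,β-epoxy carbonyl compounds to aldols and the SmI2 ketyl–olefin cyclisation of aldehydes onto enones. Ring A closes in the 6-exo-trig radical mode. C12 is controlled by C7, because the four-atom tether reaches only the face of the cyclopentenone on which it sits (cis A/B fusion), and C13 is controlled by C15, because trivalent samarium bridges the ketyl oxygen and the C15 alkoxide so that both oxygens should end on the same face. The step needs cyclisation to outrun plain reduction of aldehyde or dienone, which the intramolecular chelated arrangement should secure, and attack at C12 only, which the tether length enforces; the E enone geometry follows from the nine-membered ring, which holds C2 cis to C12.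

Step 16
Reactants: 24 (3E,7S,12S,13S,15S)-13,15-dihydroxy enone
Product: 25 target CNP0386920.1, the (3E,7S,12S,13S,15S)-13,15-diacetate
Conditions: Ac2O, Et3N, DMAP, CH2Cl2, 40 °C
Reagents that add atoms: acetic anhydride, CC(=O)OC(C)=O
Why: DMAP-catalysed acetylation should esterify the secondary C13 hydroxyl and, on warming, the tertiary C15 hydroxyl without touching any stereocentre.

Compound list
1 | 3-methylbut-2-en-1-ol | CC(C)=CCO | starting material
2 | tert-butyl(dimethyl)[(3-methylbut-2-en-1-yl)oxy]silane | CC(C)=CCO[Si](C)(C)C(C)(C)C | intermediate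
3 | (2E)-4-{[tert-butyl(dimethyl)silyl]oxy}-2-methylbut-2-en-1-ol | OC/C(C)=C/CO[Si](C)(C)C(C)(C)C | intermediate
4 | {[(2E)-4-bromo-3-methylbut-2-en-1-yl]oxy}(tert-butyl)dimethylsilane | BrC/C(C)=C/CO[Si](C)(C)C(C)(C)C | intermediate
5 | N-methylprop-2-en-1-amine | CNCC=C | starting material
6 | 1-bromo-3-chloropropane | ClCCCBr | starting material
7 | 3-chloro-N-methyl-N-(prop-2-en-1-yl)propan-1-amine | C=CCN(C)CCCCl | intermediate
8 | 1,4-dioxaspiro[4.4]nonan-7-one | O=C1CCC2(C1)OCCO2 | starting material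
9 | (2R)-2-(methoxymethyl)pyrrolidin-1-amine (RAMP) | COC[C@H]1CCCN1N | starting material
10 | (2R)-N-(1,4-dioxaspiro[4.4]nonan-7-ylidene)-2-(methoxymethyl)pyrrolidin-1-amine | COC[C@H]1CCCN1N=C1CCC2(C1)OCCO2 | intermediate
11 | (2R)-N-[(8S)-8-[(2E)-4-{[tert-butyl(dimethyl)silyl]oxy}-2-methylbut-2-en-1-yl]-1,4-dioxaspiro[4.4]nonan-7-ylidene]-2-(methoxymethyl)pyrrolidin-1-amine | COC[C@H]1CCCN1N=C1[C@@H](C/C(C)=C/CO[Si](C)(C)C(C)(C)C)CC2(C1)OCCO2 | intermediate
12 | (8S)-8-[(2E)-4-{[tert-butyl(dimethyl)silyl]oxy}-2-methylbut-2-en-1-yl]-1,4-dioxaspiro[4.4]nonan-7-one | O=C1[C@@H](C/C(C)=C/CO[Si](C)(C)C(C)(C)C)CC2(C1)OCCO2 | intermediate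
13 | (5S)-3-ethoxy-5-[(2E)-4-hydroxy-2-methylbut-2-en-1-yl]cyclopent-2-en-1-one | O=C1[C@@H](C/C(C)=C/CO)CC(OCC)=C1 | intermediate
14 | (5S)-2-bromo-3-ethoxy-5-[(2E)-4-hydroxy-2-methylbut-2-en-1-yl]cyclopent-2-en-1-one | O=C1[C@@H](C/C(C)=C/CO)CC(OCC)=C1Br | intermediate
15 | (5S)-2-ethenyl-3-ethoxy-5-[(2E)-4-hydroxy-2-methylbut-2-en-1-yl]cyclopent-2-en-1-one | O=C1[C@@H](C/C(C)=C/CO)CC(OCC)=C1C=C | intermediate
16 | (5R)-2-ethenyl-3-ethoxy-5-{[(2S,3S)-3-(hydroxymethyl)-2-methyloxiran-2-yl]methyl}cyclopent-2-en-1-one | O=C1[C@@H](C[C@]2(C)O[C@H]2CO)CC(OCC)=C1C=C | intermediate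
17 | {3-[methyl(prop-2-en-1-yl)amino]propyl}magnesium chloride | C=CCN(C)CCC[Mg]Cl | intermediate
18 | 2-ethenyl-3-ethoxy-5-{[(2S,3S)-3-(hydroxymethyl)-2-methyloxiran-2-yl]methyl}-1-{3-[methyl(prop-2-en-1-yl)amino]propyl}cyclopent-2-en-1-ol (C1 epimers, other centres as in 16) | OC1(CCCN(C)CC=C)[C@@H](C[C@]2(C)O[C@H]2CO)CC(OCC)=C1C=C | intermediate
19 | (4S)-2-ethenyl-4-{[(2S,3S)-3-(hydroxymethyl)-2-methyloxiran-2-yl]methyl}-3-{3-[methyl(prop-2-en-1-yl)amino]propyl}cyclopent-2-en-1-one | O=C1C[C@H](C[C@]2(C)O[C@H]2CO)C(CCCN(C)CC=C)=C1C=C | intermediate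
20 | (3S,9Z)-3-{[(2S,3S)-3-(hydroxymethyl)-2-methyloxiran-2-yl]methyl}-7-methyl-3,4,5,6,7,8-hexahydrocyclopenta[e]azonin-1(2H)-one | O=C1C[C@H](C[C@]2(C)O[C@H]2CO)C2=C1/C=C\CN(C)CCC2 | intermediate
21 | (2R,3S)-3-methyl-3-{[(3S,9Z)-7-methyl-1-oxo-1,2,3,4,5,6,7,8-octahydrocyclopenta[e]azonin-3-yl]methyl}oxirane-2-carbaldehyde | O=C1C[C@H](C[C@]2(C)O[C@H]2C=O)C2=C1/C=C\CN(C)CCC2 | intermediate
22 | (3S)-3-hydroxy-3-methyl-4-[(3S,9Z)-7-methyl-1-oxo-1,2,3,4,5,6,7,8-octahydrocyclopenta[e]azonin-3-yl]butanal | O=C1C[C@H](C[C@](C)(O)CC=O)C2=C1/C=C\CN(C)CCC2 | intermediate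
23 | cyclised (7S,12S,13S,15S)-13,15-diol with Z-C2=C3 double bond and C4–H (C4 epimers) | O[C@H]1C[C@@](C)(O)C[C@H]2CC(=O)C3/C=C\CN(C)CCC[C@@]321 | intermediate
24 | (3E,7S,12S,13S,15S)-13,15-dihydroxy enone (de-O-acetyl target) | O[C@H]1C[C@@](C)(O)C[C@H]2CC(=O)/C3=C/CCN(C)CCC[C@@]321 | intermediate
25 | target CNP0386920.1, (3E,7S,12S,13S,15S)-13,15-diacetate | CC(=O)O[C@H]1C[C@@](C)(OC(C)=O)C[C@H]2CC(=O)/C3=C/CCN(C)CCC[C@@]321 | target

Total step count: 16. Longest linear sequence: 14 steps (steps 1–3, then 6–16).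

Steps most likely to fail

Step 15. Plain two-electron reduction of the aldehyde or of the dienone may outrun ring closure, or chelation may fail to control the C13 configuration. The fallback sets out from 21 and comes back at 24. The epoxide alone is opened (SmI2, 2.2 equiv, MeOH, THF, −90 °C) and the hydroxy aldehyde 22 is isolated. A zerovalent-nickel hydride diene–aldehyde reductive cyclisation (Ni(cod)2, PPh3, Et3SiH, THF, then DBU) then forms C12–C13 through an allylnickel species instead of a ketyl, giving the C13 triethylsilyl ether of the cyclised enone F1 with the C13 configuration left open. HF·pyridine gives the diol as C13 epimers F2, and Dess–Martin oxidation of the secondary alcohol gives the 15-hydroxy-13-ketone F3. Chelation-controlled syn reduction (Et2BOMe, NaBH4, THF–MeOH, −78 °C) should then deliver the cis-diol 24.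

Step 13. Closure of the nine-membered ring may be slow, so that oligomerisation or catalyst decay by the amine takes over. The fallback sets out from 14 and comes back at 20. The bromide is kept and epoxidised as in step 11 to the bromo epoxy alcohol F4. N-Methylprop-2-yn-1-amine is alkylated with 6 to the propargylamine F5, and kinetic radical hydrostannation (Bu3SnH, Et3B cat., −78 °C) gives the Z-vinylstannane chloroamine F6. Its Grignard reagent is added to F4 as in step 12 to give the bromo enone stannane F7. An intramolecular Stille coupling (Pd2(dba)3, AsPh3, high dilution) then closes ring C at C3–C4 and gives 20.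

Step 6. Deprotonation next to the ketal with β-elimination, or incomplete facial control, may erode the yield or the configuration at C7. The fallback sets out from 4 and comes back at 13. 3-(2-Methyl-1,3-dioxolan-2-yl)propanoic acid is coupled (pivaloyl chloride, then lithiated (S)-4-benzyl-1,3-oxazolidin-2-one) to the N-acyl oxazolidinone F8. Evans alkylation (NaN(SiMe3)2, THF, −78 °C, then 4) gives the alkylated imide F9, and aqueous acid removes ketal and silyl ether to give the keto imide alcohol F10. Intramolecular Claisen condensation of the methyl ketone enolate onto the imide carbonyl (LiN(SiMe3)2, THF, −78 to 0 °C) releases the auxiliary and gives the (4S)-4-substituted cyclopentane-1,3-dione F11. Its less hindered carbonyl is etherified (EtOH, TsOH cat.) to 13.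

Further compounds
F1 | step 15 | C13 triethylsilyl ether of the cyclised enone (C13 configuration open) | CC[Si](CC)(CC)OC1C[C@@](C)(O)C[C@H]2CC(=O)/C3=C/CCN(C)CCC[C@@]321
F2 | step 15 | cyclised 13,15-diol as C13 epimers | OC1C[C@@](C)(O)C[C@H]2CC(=O)/C3=C/CCN(C)CCC[C@@]321
F3 | step 15 | 15-hydroxy-13-ketone | O=C1C[C@@](C)(O)C[C@H]2CC(=O)/C3=C/CCN(C)CCC[C@@]321
F4 | step 13 | (5S)-2-bromo-3-ethoxy-5-{[(2S,3S)-3-(hydroxymethyl)-2-methyloxiran-2-yl]methyl}cyclopent-2-en-1-one | O=C1[C@@H](C[C@]2(C)O[C@H]2CO)CC(OCC)=C1Br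
F5 | step 13 | 3-chloro-N-methyl-N-(prop-2-yn-1-yl)propan-1-amine | C#CCN(C)CCCCl
F6 | step 13 | (2Z)-N-(3-chloropropyl)-N-methyl-3-(tributylstannyl)prop-2-en-1-amine | CCCC[Sn](CCCC)(CCCC)/C=C\CN(C)CCCCl
F7 | step 13 | (4S)-2-bromo-4-{[(2S,3S)-3-(hydroxymethyl)-2-methyloxiran-2-yl]methyl}-3-(3-{methyl[(2Z)-3-(tributylstannyl)prop-2-en-1-yl]amino}propyl)cyclopent-2-en-1-one | O=C1C[C@H](C[C@]2(C)O[C@H]2CO)C(CCCN(C)C/C=C\[Sn](CCCC)(CCCC)CCCC)=C1Br
F8 | step 6 | (4S)-4-benzyl-3-[3-(2-methyl-1,3-dioxolan-2-yl)propanoyl]-1,3-oxazolidin-2-one | CC1(CCC(=O)N2[C@@H](Cc3ccccc3)COC2=O)OCCO1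
F9 | step 6 | (4S)-4-benzyl-3-[(2S,4E)-6-{[tert-butyl(dimethyl)silyl]oxy}-4-methyl-2-[(2-methyl-1,3-dioxolan-2-yl)methyl]hex-4-enoyl]-1,3-oxazolidin-2-one | CC1(C[C@H](C/C(C)=C/CO[Si](C)(C)C(C)(C)C)C(=O)N2[C@@H](Cc3ccccc3)COC2=O)OCCO1
F10 | step 6 | (4S)-4-benzyl-3-[(2S,4E)-6-hydroxy-4-methyl-2-(2-oxopropyl)hex-4-enoyl]-1,3-oxazolidin-2-one | CC(=O)C[C@H](C/C(C)=C/CO)C(=O)N1[C@@H](Cc2ccccc2)COC1=O
F11 | step 6 | (4S)-4-[(2E)-4-hydroxy-2-methylbut-2-en-1-yl]cyclopentane-1,3-dione | O=C1CC(=O)[C@@H](C/C(C)=C/CO)C1
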